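**Plan**

- Enabling feature: in the seven-membered ring the acetoxy carbon lies between the CH2 on the methyl-bearing fusion carbon and the carbon carrying the exocyclic CH2. Removing the CH2–CH2 pair that links this methylene carbon to the fusion CH leaves a cyclopentenone (carbonyl carbon = acetoxy carbon) fused to the five-membered ring, i.e. a bicyclo[3.3.0]octenone open to a (2+2+1) cycloaddition.
- Cuts: (a) the two ring bonds of that CH2–CH2 pair (ethylene; the fusion C–H and the C=CH2 appear when the cyclobutane is reopened by a radical); (b) the bond between the two fusion carbons and both bonds to the acetoxy carbon (1,6-enyne + CO); (c) the five-ring CH2–CH2 bond (alkyl–allyl coupling), the ring CH–alkyne bond (epoxide opening) and the alkyne–CH2OH bond.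
- Forward order: geraniol epoxide, C2 alkynylation, methallyl coupling and hydroxymethylation give the enyne; step 8 closes the cyclopentane and the cyclopentenone together; ethylene photoadduct, iodide and radical fragmentation convert the cyclopentenone into the methylenecycloheptane; side-chain transposition, acetate and desilylation finish.
- Stereochemistry: carbinol carbon and side-chain-bearing ring CH from Sharpless epoxidation plus invertive opening; quaternary methyl carbon from the propargylic centre in step 8; fusion CH from hydrogen-atom transfer anti to methyl and side chain; acetoxy carbon from hydroxyl-directed reduction followed by Mitsunobu inversion; E-alkene from selenoxide syn-elimination.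

Key step: step 8

Remark: the oxirane CH made in step 9 (and the selenium-bearing carbon of 24) is carried as both configurations, because it becomes an alkene carbon in step 14; the SMILES leave it undefined. Compounds 3, 10, 13 and 19 are taken as purchased.

**Route**

Step 1
Reactants: 1 geraniol
Product: 2 (2S,3S)-2,3-epoxygeraniol
Conditions: Ti(OiPr)4 (cat.), L-(+)-diethyl tartrate (cat.), t-BuOOH, 4 Å MS, CH2Cl2, −20 °C
Reagents that add atoms: tert-butyl hydroperoxide, CC(C)(C)OO
Why: Sharpless asymmetric epoxidation of an E-allylic alcohol, which with L-(+)-tartrate should give the (2S,3S)-epoxide and so fixes the future carbinol carbon and, after inversion in step 2, the ring CH that carries the side chain.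

Step 2
Reactants: 2 (2S,3S)-2,3-epoxygeraniol; 3 ethynyltrimethylsilane
Product: 7 (2R,3S)-3,7-dimethyl-2-[(trimethylsilyl)ethynyl]oct-6-ene-1,3-diol, via lithium acetylide 4 (not isolated), via alkynyltrimethylaluminate 5 (not isolated), via alkoxyaluminate 6 (not isolated)
Conditions: 3, n-BuLi, toluene, −78 → 0 °C; AlMe3, 0 °C; then 2, 0 °C → rt; aq. sodium potassium tartrate
Reagents that add atoms: none
Why: The hydroxyl of 2 binds to the alkynylaluminate and the alkynyl group is delivered inside this ate complex to C2 (five-membered transition state, C3 being tertiary and more remote), an SN2 opening with inversion that is the C2-selective alkynylation of 2,3-epoxy alcohols by alkynylaluminium ate complexes and parallels C2 hydride delivery by aluminium hydrides.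

Step 3
Reactants: 7 (2R,3S)-3,7-dimethyl-2-[(trimethylsilyl)ethynyl]oct-6-ene-1,3-diol
Product: 8 (2R,3S)-3-hydroxy-3,7-dimethyl-2-[(trimethylsilyl)ethynyl]oct-6-en-1-yl 4-methylbenzenesulfonate
Conditions: TsCl, Et3N, DMAP (cat.), CH2Cl2, 0 °C
Reagents that add atoms: p-toluenesulfonyl chloride, Cc1ccc(cc1)S(Cl)(=O)=O
Why: Sulfonylation is selective for the primary hydroxyl because the tertiary one is too hindered to react with TsCl under these conditions.

Step 4
Reactants: 8 primary tosylate
Product: 9 (2R,3S)-3,7-dimethyl-3-(triethylsilyloxy)-2-[(trimethylsilyl)ethynyl]oct-6-en-1-yl 4-methylbenzenesulfonate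
Conditions: TESOTf, 2,6-lutidine, CH2Cl2, −78 → 0 °C
Reagents that add atoms: triethylsilyl trifluoromethanesulfonate, CC[Si](CC)(CC)OS(=O)(=O)C(F)(F)F
Why: Silyl triflate with a hindered base silylates the tertiary alcohol without touching the tosylate, which prevents oxetane formation in step 5 and, later, tetrahydrofuran formation with the side-chain epoxide.

Step 5
Reactants: 9 silylated tosylate; 10 2-methylallylmagnesium chloride
Product: 11 (3S)-6-methyl-3-[(2S)-6-methyl-2-(triethylsilyloxy)hept-5-en-2-yl]-1-(trimethylsilyl)hept-6-en-1-yne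
Conditions: 10 (THF solution), Li2CuCl4 (cat.), THF, −40 → 0 °C
Reagents that add atoms: none
Why: Copper-catalysed coupling of a primary tosylate with an allylic Grignard reagent (Kochi-type), in which the C-silylated alkyne offers no propargylic leaving group for an SN2' pathway and the stereocentres are not involved.

Step 6
Reactants: 11 silylated enyne
Product: 12 (3S)-6-methyl-3-[(2S)-6-methyl-2-(triethylsilyloxy)hept-5-en-2-yl]hept-6-en-1-yne
Conditions: K2CO3, MeOH, rt
Reagents that add atoms: none
Why: Carbonate-catalysed methanolysis cleaves the alkynyl C–Si bond selectively in the presence of the hindered tertiary triethylsilyl ether.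

Step 7
Reactants: 12 terminal alkyne; 13 formaldehyde (used as paraformaldehyde)
Product: 15 (4S)-7-methyl-4-[(2S)-6-methyl-2-(triethylsilyloxy)hept-5-en-2-yl]oct-7-en-2-yn-1-ol, via lithium acetylide 14 (not isolated)
Conditions: n-BuLi, THF, −78 °C; then (CH2O)n, −78 °C → rt
Reagents that add atoms: none
Why: Acetylide addition to formaldehyde gives the propargylic alcohol whose CH2 carbon becomes the exocyclic methylene and whose hydroxyl later directs the ketone reduction and becomes the radical leaving group.

Step 8
Reactants: 15 1,6-enyne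
Product: 17 (5R,8S)-2-(hydroxymethyl)-5-methyl-8-[(2S)-6-methyl-2-(triethylsilyloxy)hept-5-en-2-yl]bicyclo[3.3.0]oct-1-en-3-one, via alkyne–Co2(CO)6 complex 16 (not isolated)
Conditions: Co2(CO)8, CH2Cl2, rt; then N-methylmorpholine N-oxide, 0 °C → rt
Reagents that add atoms: dicobalt octacarbonyl Co2(CO)8 (source of the carbonyl group), O=C=[Co](=C=O)(=C=O)(=C=O)[Co](=C=O)(=C=O)(=C=O)=C=O
Why: Co2(CO)8 forms the alkyne–Co2(CO)6 complex 16; N-oxide removal of one CO ligand opens a site for the tethered 1,1-disubstituted alkene, which inserts into the Co–C bond of the inner alkyne carbon, and CO insertion with reductive elimination then releases the enone. This is the intramolecular Pauson–Khand reaction of a 1,6-enyne with a 2-substituted allyl terminus, the known entry to angularly methylated bicyclo[3.3.0]octenones. The carbocyclic ring closes in a 5-exo sense by alkene insertion, joining the inner alkyne carbon to the methyl-bearing alkene carbon; the cyclopentenone closes by CO insertion and reductive elimination, the carbonyl carbon bonding to the outer alkyne carbon and to the alkene CH2. The single new stereocentre, the quaternary methyl carbon, is controlled by the propargylic stereocentre: its bulky silyloxyalkyl group should take the exo (convex) position in the forming metallacycle, away from the cobalt cluster and the CH2OH on the alkyne, which places the methyl cis to it. Chemoselectivity for the 1,1-disubstituted alkene over the trisubstituted one follows from tether length (1,6- against 1,7-enyne) and the lower substitution of the reacting alkene.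

Step 9
Reactants: 17 bicyclic enone
Product: 18 side-chain epoxide of 17 [8-substituent (2S)-5-(3,3-dimethyloxiran-2-yl)-2-(triethylsilyloxy)pentan-2-yl]
Conditions: mCPBA, NaHCO3, CH2Cl2, 0 °C
Reagents that add atoms: 3-chloroperoxybenzoic acid, OOC(=O)c1cccc(Cl)c1
Why: Prilezhaev epoxidation selects the electron-rich trisubstituted alkene over the electron-poor enone, masking it against intramolecular photocycloaddition and radical cyclisation; the new oxirane CH forms in both configurations, which is harmless.

Step 10
Reactants: 18 epoxy enone; 19 ethylene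
Product: 20 (1R,4S,7R,10S)-4-(hydroxymethyl)-7-methyl-10-[(2S)-5-(3,3-dimethyloxiran-2-yl)-2-(triethylsilyloxy)pentan-2-yl]tricyclo[5.3.0.0^{1,4}]decan-5-one
Conditions: hν (medium-pressure Hg lamp, Pyrex filter), CH2Cl2 saturated with 19, −78 °C
Reagents that add atoms: none
Why: Triplet enone–alkene (2+2) photocycloaddition, in which the cyclobutane must be cis-fused to the cyclopentanone and the diquinane can only be cis-fused, so ethylene should add on the face of the angular methyl; the two new quaternary centres are erased again in step 13.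

Step 11
Reactants: 20 tricyclic β-hydroxy ketone
Product: 21 (1R,4S,5R,7R,10S)-4-(hydroxymethyl)-7-methyl-10-[(2S)-5-(3,3-dimethyloxiran-2-yl)-2-(triethylsilyloxy)pentan-2-yl]tricyclo[5.3.0.0^{1,4}]decan-5-ol
Conditions: Me4NBH(OAc)3, MeCN/AcOH (10:1), −30 → 0 °C
Reagents that add atoms: none
Why: Hydroxyl-directed reduction of a β-hydroxy ketone (Evans–Saksena type), in which the primary hydroxyl exchanges onto boron and hydride is delivered intramolecularly to the carbonyl face bearing the CH2OH group, so the new hydroxyl should end on the cyclobutane face, cis to the angular methyl, as needed for the inversion in step 15; the small proportion of acetic acid and the low temperature are chosen to spare the epoxide.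

Step 12
Reactants: 21 tricyclic diol
Product: 22 (1R,4R,5R,7R,10S)-4-(iodomethyl)-7-methyl-10-[(2S)-5-(3,3-dimethyloxiran-2-yl)-2-(triethylsilyloxy)pentan-2-yl]tricyclo[5.3.0.0^{1,4}]decan-5-ol
Conditions: I2, PPh3, imidazole, toluene, rt → 60 °C
Reagents that add atoms: iodine, [I][I]
Why: Appel-type iodination is selective for the primary over the hindered secondary hydroxyl and is the established way to convert cyclobutylcarbinols of enone photoadducts into iodides, the imidazole buffer protecting the epoxide and the trans arrangement of the two oxygens excluding oxetane formation.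

Step 13
Reactants: 22 iodide
Product: 23 (1S,3aR,5R,8aS)-3a-methyl-6-methylidene-1-[(2S)-5-(3,3-dimethyloxiran-2-yl)-2-(triethylsilyloxy)pentan-2-yl]decahydroazulen-5-ol
Conditions: Bu3SnH (slow addition), AIBN (cat.), benzene, 80 °C
Reagents that add atoms: none
Why: Iodine abstraction gives a cyclobutylcarbinyl radical whose β-scission breaks the strained bond to the fully substituted neighbouring carbon (tertiary radical, ring expansion to the methylenecycloheptane), and that radical should take hydrogen from Bu3SnH on the face opposite the angular methyl and the side chain, setting the trans ring fusion; slow addition keeps the hydride concentration low so that fragmentation precedes reduction.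

Step 14
Reactants: 23 epoxy allylic alcohol
Product: 25 (1S,3aR,5R,8aS)-1-[(2S,4E)-6-hydroxy-6-methyl-2-(triethylsilyloxy)hept-4-en-2-yl]-3a-methyl-6-methylidenedecahydroazulen-5-ol, via hydroxy selenide 24 (not isolated)
Conditions: (PhSe)2, NaBH4, EtOH, reflux; then THF, pyridine, 30% H2O2, 0 °C → rt
Reagents that add atoms: none
Why: Selenolate opens the trisubstituted epoxide at its secondary carbon (SN2) and the derived selenoxide undergoes syn-elimination away from the carbinol carbon, the standard epoxide-to-allylic-alcohol transposition, which should give the E-alkene; pyridine suppresses epoxidation of the ring methylene by perseleninic acid.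

Step 15
Reactants: 25 diol
Product: 26 (1S,3aR,5S,8aS)-1-[(2S,4E)-6-hydroxy-6-methyl-2-(triethylsilyloxy)hept-4-en-2-yl]-3a-methyl-6-methylidenedecahydroazulen-5-yl acetate
Conditions: AcOH, PPh3, DIAD, toluene, 0 °C → rt
Reagents that add atoms: acetic acid, CC(=O)O
Why: Mitsunobu reaction in which only the secondary allylic alcohol is activated (the tertiary alcohol and the silyl ether are inert) and acetate displaces the oxyphosphonium group with inversion from the face opposite the angular methyl, giving the acetate trans to that methyl.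

Step 16
Reactants: 26 silylated acetate
Product: 27 (1S,3aR,5S,8aS)-1-[(2S,4E)-2,6-dihydroxy-6-methylhept-4-en-2-yl]-3a-methyl-6-methylidenedecahydroazulen-5-yl acetate
Conditions: HF·pyridine, pyridine, THF, 0 °C → rt
Reagents that add atoms: none
Why: Buffered fluoride desilylation cleaves the tertiary triethylsilyl ether while sparing the allylic acetate and the two tertiary alcohols.

**Compound list**

1 | geraniol, (2E)-3,7-dimethylocta-2,6-dien-1-ol | CC(C)=CCC/C(C)=C/CO | starting material
2 | (2S,3S)-2,3-epoxygeraniol, [(2S,3S)-3-methyl-3-(4-methylpent-3-enyl)oxiran-2-yl]methanol | OC[C@@H]1O[C@@]1(C)CCC=C(C)C | intermediate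
3 | ethynyltrimethylsilane | C#C[Si](C)(C)C | starting material
4 | lithium (trimethylsilyl)acetylide | [Li]C#C[Si](C)(C)C | intermediate (not isolated)
5 | lithium trimethyl[(trimethylsilyl)ethynyl]aluminate | [Li+].C[Al-](C)(C)C#C[Si](C)(C)C | intermediate (not isolated)
6 | lithium dimethyl[(trimethylsilyl)ethynyl]aluminate carrying the alkoxide of 2 on aluminium | [Li+].C[Al-](C)(C#C[Si](C)(C)C)OC[C@@H]1O[C@@]1(C)CCC=C(C)C | intermediate (not isolated)
7 | (2R,3S)-3,7-dimethyl-2-[(trimethylsilyl)ethynyl]oct-6-ene-1,3-diol | OC[C@@H](C#C[Si](C)(C)C)[C@@](C)(O)CCC=C(C)C | intermediate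
8 | (2R,3S)-3-hydroxy-3,7-dimethyl-2-[(trimethylsilyl)ethynyl]oct-6-en-1-yl 4-methylbenzenesulfonate | Cc1ccc(cc1)S(=O)(=O)OC[C@@H](C#C[Si](C)(C)C)[C@@](C)(O)CCC=C(C)C | intermediate
9 | (2R,3S)-3,7-dimethyl-3-(triethylsilyloxy)-2-[(trimethylsilyl)ethynyl]oct-6-en-1-yl 4-methylbenzenesulfonate | Cc1ccc(cc1)S(=O)(=O)OC[C@@H](C#C[Si](C)(C)C)[C@@](C)(O[Si](CC)(CC)CC)CCC=C(C)C | intermediate
10 | 2-methylallylmagnesium chloride | CC(=C)C[Mg]Cl | starting material
11 | (3S)-6-methyl-3-[(2S)-6-methyl-2-(triethylsilyloxy)hept-5-en-2-yl]-1-(trimethylsilyl)hept-6-en-1-yne | C[Si](C)(C)C#C[C@@H]([C@@](C)(O[Si](CC)(CC)CC)CCC=C(C)C)CCC(C)=C | intermediate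
12 | (3S)-6-methyl-3-[(2S)-6-methyl-2-(triethylsilyloxy)hept-5-en-2-yl]hept-6-en-1-yne | C#C[C@@H]([C@@](C)(O[Si](CC)(CC)CC)CCC=C(C)C)CCC(C)=C | intermediate
13 | formaldehyde (used as paraformaldehyde) | C=O | starting material
14 | lithium acetylide of 12 | [Li]C#C[C@@H]([C@@](C)(O[Si](CC)(CC)CC)CCC=C(C)C)CCC(C)=C | intermediate (not isolated)
15 | (4S)-7-methyl-4-[(2S)-6-methyl-2-(triethylsilyloxy)hept-5-en-2-yl]oct-7-en-2-yn-1-ol | OCC#C[C@@H]([C@@](C)(O[Si](CC)(CC)CC)CCC=C(C)C)CCC(C)=C | intermediate
16 | Co2(CO)6 complex of the alkyne of 15 (both alkyne carbons bridging the Co–Co bond) | OCC12C3([C@@H]([C@@](C)(O[Si](CC)(CC)CC)CCC=C(C)C)CCC(C)=C)[Co]1(=C=O)(=C=O)(=C=O)[Co]23(=C=O)(=C=O)=C=O | intermediate (not isolated)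
17 | (5R,8S)-2-(hydroxymethyl)-5-methyl-8-[(2S)-6-methyl-2-(triethylsilyloxy)hept-5-en-2-yl]bicyclo[3.3.0]oct-1-en-3-one (angular methyl cis to the side chain) | OCC1=C2[C@@H]([C@@](C)(O[Si](CC)(CC)CC)CCC=C(C)C)CC[C@]2(C)CC1=O | intermediate
18 | (5R,8S)-2-(hydroxymethyl)-5-methyl-8-[(2S)-5-(3,3-dimethyloxiran-2-yl)-2-(triethylsilyloxy)pentan-2-yl]bicyclo[3.3.0]oct-1-en-3-one (both oxirane CH configurations) | OCC1=C2[C@@H]([C@@](C)(O[Si](CC)(CC)CC)CCC3OC3(C)C)CC[C@]2(C)CC1=O | intermediate
19 | ethylene | C=C | starting material
20 | (1R,4S,7R,10S)-4-(hydroxymethyl)-7-methyl-10-[(2S)-5-(3,3-dimethyloxiran-2-yl)-2-(triethylsilyloxy)pentan-2-yl]tricyclo[5.3.0.0^{1,4}]decan-5-one (cyclobutane and angular methyl on one face of the cyclopentanone, CH2OH and the other five-membered ring on the opposite face) | OC[C@@]12C(=O)C[C@@]3(C)CC[C@H]([C@@](C)(O[Si](CC)(CC)CC)CCC4OC4(C)C)[C@]31CC2 | intermediate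
21 | (1R,4S,5R,7R,10S)-4-(hydroxymethyl)-7-methyl-10-[(2S)-5-(3,3-dimethyloxiran-2-yl)-2-(triethylsilyloxy)pentan-2-yl]tricyclo[5.3.0.0^{1,4}]decan-5-ol (secondary OH cis to the angular methyl, trans to CH2OH) | OC[C@@]12[C@H](O)C[C@@]3(C)CC[C@H]([C@@](C)(O[Si](CC)(CC)CC)CCC4OC4(C)C)[C@]31CC2 | intermediate
22 | (1R,4R,5R,7R,10S)-4-(iodomethyl)-7-methyl-10-[(2S)-5-(3,3-dimethyloxiran-2-yl)-2-(triethylsilyloxy)pentan-2-yl]tricyclo[5.3.0.0^{1,4}]decan-5-ol | IC[C@@]12[C@H](O)C[C@@]3(C)CC[C@H]([C@@](C)(O[Si](CC)(CC)CC)CCC4OC4(C)C)[C@]31CC2 | intermediate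
23 | (1S,3aR,5R,8aS)-3a-methyl-6-methylidene-1-[(2S)-5-(3,3-dimethyloxiran-2-yl)-2-(triethylsilyloxy)pentan-2-yl]decahydroazulen-5-ol (trans-fused; OH cis to the angular methyl) | C=C1CC[C@H]2[C@@H]([C@@](C)(O[Si](CC)(CC)CC)CCC3OC3(C)C)CC[C@]2(C)C[C@H]1O | intermediate
24 | (1S,3aR,5R,8aS)-1-[(2S)-6-hydroxy-6-methyl-5-(phenylselanyl)-2-(triethylsilyloxy)heptan-2-yl]-3a-methyl-6-methylidenedecahydroazulen-5-ol (both configurations at the selenium-bearing carbon) | C=C1CC[C@H]2[C@@H]([C@@](C)(O[Si](CC)(CC)CC)CCC([Se]c3ccccc3)C(C)(C)O)CC[C@]2(C)C[C@H]1O | intermediate (not isolated)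
25 | (1S,3aR,5R,8aS)-1-[(2S,4E)-6-hydroxy-6-methyl-2-(triethylsilyloxy)hept-4-en-2-yl]-3a-methyl-6-methylidenedecahydroazulen-5-ol | C=C1CC[C@H]2[C@@H]([C@@](C)(O[Si](CC)(CC)CC)C/C=C/C(C)(C)O)CC[C@]2(C)C[C@H]1O | intermediate
26 | (1S,3aR,5S,8aS)-1-[(2S,4E)-6-hydroxy-6-methyl-2-(triethylsilyloxy)hept-4-en-2-yl]-3a-methyl-6-methylidenedecahydroazulen-5-yl acetate | C=C1CC[C@H]2[C@@H]([C@@](C)(O[Si](CC)(CC)CC)C/C=C/C(C)(C)O)CC[C@]2(C)C[C@@H]1OC(C)=O | intermediate
27 | (1S,3aR,5S,8aS)-1-[(2S,4E)-2,6-dihydroxy-6-methylhept-4-en-2-yl]-3a-methyl-6-methylidenedecahydroazulen-5-yl acetate (CNP0290154.1) | C=C1CC[C@H]2[C@@H]([C@@](C)(O)C/C=C/C(C)(C)O)CC[C@]2(C)C[C@@H]1OC(C)=O | target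

**Step count and risks**

Total: 16 steps. Longest linear sequence: 16 steps (1 → 27); 3, 10, 13 and 19 enter as purchased reagents.

Steps most likely to fail:

1. Step 2. The alkynyl group may be transferred to the tertiary oxirane carbon, or transfer at the hindered C2 may be so slow that the epoxy alkoxide isomerises or decomposes first. Fallback, setting out from 2: the primary hydroxyl is tosylated (TsCl, Et3N, DMAP) to the epoxy tosylate F1. The tosylate is displaced by 10 under Li2CuCl4 catalysis to give the hydrocarbon epoxide F2, in which the secondary oxirane carbon no longer has an electron-withdrawing oxygen neighbour. The oxirane is then opened at that carbon with lithium acetylide–ethylenediamine complex in DMSO (intermolecular SN2, same inversion) to give the tertiary alcohol F3. Silylation with TESOTf/2,6-lutidine returns to the route at 12.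

2. Step 10. Capture of the triplet enone by dissolved ethylene may be too slow on a face flanked by the angular methyl and the side chain, so that photoreduction or decomposition of the enone takes over. Fallback, setting out from 18: irradiation in the presence of a large excess of (E)-1,2-dichloroethene as co-solvent gives the dichlorocyclobutane F4. Bu3SnH/AIBN in hot toluene removes both chlorines by reductive elimination to give the cyclobutene F5. Hydrogenation over Pd/C (no other C=C bond is present at this stage) returns to the route at 20.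

3. Step 15. The oxyphosphonium intermediate may be attacked at the methylene terminus (SN2' displacement to a primary allylic acetate) or may eliminate to a diene instead of undergoing direct displacement. Fallback, setting out from 25: MnO2 oxidises the secondary allylic alcohol to the α-methylene cycloheptanone F6. Reagent-controlled reduction with (R)-2-methyl-CBS-oxazaborolidine and catecholborane gives the epimeric allylic alcohol F7. Ac2O/pyridine then acetylates its secondary hydroxyl selectively, returning to the route at 26.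

Further compounds
F1 | step 2 | [(2S,3S)-3-methyl-3-(4-methylpent-3-enyl)oxiran-2-yl]methyl 4-methylbenzenesulfonate | Cc1ccc(cc1)S(=O)(=O)OC[C@@H]1O[C@@]1(C)CCC=C(C)C
F2 | step 2 | (2S,3S)-2-methyl-3-(3-methylbut-3-enyl)-2-(4-methylpent-3-enyl)oxirane | CC(=C)CC[C@@H]1O[C@@]1(C)CCC=C(C)C
F3 | step 2 | (3S,4S)-4,8-dimethyl-3-(3-methylbut-3-enyl)non-7-en-1-yn-4-ol | C#C[C@@H]([C@@](C)(O)CCC=C(C)C)CCC(C)=C
F4 | step 10 | 2,3-dichloro derivative of 20 (both configurations at the CHCl carbons) | OC[C@@]12C(=O)C[C@@]3(C)CC[C@H]([C@@](C)(O[Si](CC)(CC)CC)CCC4OC4(C)C)[C@]31C(Cl)C2Cl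
F5 | step 10 | 2,3-didehydro derivative of 20 (cyclobutene) | OC[C@@]12C(=O)C[C@@]3(C)CC[C@H]([C@@](C)(O[Si](CC)(CC)CC)CCC4OC4(C)C)[C@]31C=C2
F6 | step 15 | (1S,3aR,8aS)-1-[(2S,4E)-6-hydroxy-6-methyl-2-(triethylsilyloxy)hept-4-en-2-yl]-3a-methyl-6-methylideneoctahydroazulen-5(1H)-one | C=C1CC[C@H]2[C@@H]([C@@](C)(O[Si](CC)(CC)CC)C/C=C/C(C)(C)O)CC[C@]2(C)CC1=O
F7 | step 15 | (1S,3aR,5S,8aS)-1-[(2S,4E)-6-hydroxy-6-methyl-2-(triethylsilyloxy)hept-4-en-2-yl]-3a-methyl-6-methylidenedecahydroazulen-5-ol | C=C1CC[C@H]2[C@@H]([C@@](C)(O[Si](CC)(CC)CC)C/C=C/C(C)(C)O)CC[C@]2(C)C[C@@H]1O
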